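**Plan**

1. The target is read as three (2R,3R)-epiafzelechin units joined 4β→8 twice (top unit rings A/C/B, middle D/F/E, lower G/I/H). Cuts, in order: C4–C4a of ring C; C4 (ring C)–C8 (ring D); C4 (ring F)–C8 (ring G); then the O1–C8a aryl ether and the C2–C3 bond of the top three-carbon chain.
2. Enabling feature: C4 of ring C is a benzhydryl carbon between two phloroglucinol rings. C8 of ring D has oxygens at C7 and C8a (ortho) and C5 (para), so ring D can carry a cation at C4 as well as ring A usually does. Ring A, as a 3,5-dibenzyloxyphenyl ether on O1, has two equivalent ortho carbons, so ring C can close last by Friedel–Crafts attack of ring A on a ring D-stabilised cation.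
3. Forward: rings G/I/H and D/F/E come intact from (−)-epiafzelechin and are joined by a flavan-4-yl cation coupling to an 8-bromo dimer. The chain C4–C3–C2 with ring B, and ring A on O1, is built by glycolate aldol, C–O coupling and oxidation. Bromine–lithium exchange joins C8 (ring D) to C4, ring C closes, and hydrogenolysis follows.
4. Stereochemistry: C2/C3 of the middle and lower units come from (−)-epiafzelechin; C4 of ring F from attack anti to the axial 3-OBn; C2/C3 of ring C from an Evans syn aldol (kept through an O-arylation with retention); C4 of ring C from the ring closure, under control of C3.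
5. Helpers: Br at C8 of ring D (blocks self-coupling, then becomes the metalation site), the C4 hydroxyl (leaving group), twelve benzyl ethers (removed last).

Key step: step 14

Remark: (−)-epiafzelechin (15) is taken as a purchasable natural product whose (2R,3R) configuration supplies the middle and lower units, and 1,3-bis(benzyloxy)-5-bromobenzene (11) as a catalogue compound.

**Route**

Step 1
Reactants: 1 (S)-4-benzyl-1,3-oxazolidin-2-one; 2 (benzyloxy)acetyl chloride
Product: 4 (S)-4-benzyl-3-[(benzyloxy)acetyl]-1,3-oxazolidin-2-one, via lithium oxazolidinide 3 (not isolated)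
Conditions: n-BuLi, THF, −78 °C; then 2, −78 → 0 °C
Reagents that add atoms: none
Why: N-acylation of the lithiated Evans auxiliary by an acid chloride is fast at −78 °C and touches no stereocentre.

Step 2
Reactants: 4 (S)-4-benzyl-3-[(benzyloxy)acetyl]-1,3-oxazolidin-2-one; 5 4-(benzyloxy)benzaldehyde
Product: 8 (S)-4-benzyl-3-[(2S,3R)-2-(benzyloxy)-3-[4-(benzyloxy)phenyl]-3-hydroxypropanoyl]-1,3-oxazolidin-2-one, via boron enolate 6 (not isolated), via boron aldolate 7 (not isolated)
Conditions: Bu2BOTf, i-Pr2NEt, CH2Cl2, −78 → 0 °C; then 5, −78 → 0 °C; then pH 7 buffer, MeOH, H2O2, 0 °C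
Reagents that add atoms: none
Why: Evans syn aldol reaction, in which the Z-boron enolate 6 reacts through a Zimmerman–Traxler chair on the face away from the C4 benzyl group of the auxiliary, which should set both new stereocentres as (2S,3R) (the future C3 and C2 of ring C) with the benzyl ether already on the future 3-oxygen.

Step 3
Reactants: 8 aldol adduct
Product: 9 (1R,2R)-2-(benzyloxy)-1-[4-(benzyloxy)phenyl]propane-1,3-diol
Conditions: LiBH4, H2O (1 equiv), Et2O, 0 °C
Reagents that add atoms: none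
Why: Reductive cleavage of the N-acyl oxazolidinone by LiBH4 should give the primary alcohol and release the auxiliary without touching the two stereocentres or the benzyl ethers.

Step 4
Reactants: 9 (1R,2R)-2-(benzyloxy)-1-[4-(benzyloxy)phenyl]propane-1,3-diol
Product: 10 (1R,2R)-2-(benzyloxy)-1-[4-(benzyloxy)phenyl]-3-[(tert-butyldiphenylsilyl)oxy]propan-1-ol
Conditions: TBDPSCl, imidazole, CH2Cl2, 0 °C
Reagents that add atoms: tert-butyl(chloro)diphenylsilane, CC(C)(C)[Si](Cl)(c1ccccc1)c1ccccc1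
Why: Silylation with the bulky chlorosilane should be selective for the primary hydroxyl over the hindered secondary benzylic one, and this silyl group resists oxygen-to-oxygen migration under the basic conditions of step 5.

Step 5
Reactants: 10 silyl ether alcohol; 11 1,3-bis(benzyloxy)-5-bromobenzene
Product: 12 tert-butyl{[(2R,3R)-2-(benzyloxy)-3-[4-(benzyloxy)phenyl]-3-[3,5-bis(benzyloxy)phenoxy]propyl]oxy}diphenylsilane
Conditions: CuI (cat.), 3,4,7,8-tetramethyl-1,10-phenanthroline, Cs2CO3, toluene, 110 °C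
Reagents that add atoms: none
Why: Ullmann-type copper-catalysed C–O coupling of a secondary alkoxide with an aryl bromide, in which the carbinol C–O bond is not broken, so the benzylic stereocentre (future C2 of ring C) is retained while ring A is attached through the future O1.

Step 6
Reactants: 12 aryl ether silyl ether
Product: 13 (2R,3R)-2-(benzyloxy)-3-[4-(benzyloxy)phenyl]-3-[3,5-bis(benzyloxy)phenoxy]propan-1-ol
Conditions: TBAF, THF, 0 °C → rt
Reagents that add atoms: none
Why: Fluoride-mediated cleavage of the silyl ether leaves the benzyl and aryl ethers and both stereocentres untouched.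

Step 7
Reactants: 13 primary alcohol
Product: 14 (2S,3R)-2-(benzyloxy)-3-[4-(benzyloxy)phenyl]-3-[3,5-bis(benzyloxy)phenoxy]propanal
Conditions: DMP, pyridine, CH2Cl2, 0 °C → rt; used crude
Reagents that add atoms: none
Why: Dess–Martin oxidation under buffered, non-basic conditions should give the aldehyde without epimerisation at the α-carbon or β-elimination of the aryloxide.

Step 8
Reactants: 15 (−)-epiafzelechin
Product: 16 5,7,4'-tri-O-benzyl-(−)-epiafzelechin
Conditions: BnBr (3.3 equiv), K2CO3, DMF, 0 °C → rt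
Reagents that add atoms: benzyl bromide, BrCc1ccccc1
Why: Williamson etherification in which K2CO3 deprotonates only the three phenols, so the 3-OH stays free and C2/C3 are kept.

Step 9
Reactants: 16 5,7,4'-tri-O-benzyl-(−)-epiafzelechin
Product: 17 3,5,7,4'-tetra-O-benzyl-(−)-epiafzelechin
Conditions: NaH, BnBr, DMF, 0 °C → rt
Reagents that add atoms: benzyl bromide, BrCc1ccccc1
Why: Williamson etherification of the remaining secondary alcohol through its sodium alkoxide; with no free phenol left the pyran ring cannot open to a quinone methide, so C2 and C3 are kept.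

Step 10
Reactants: 17 3,5,7,4'-tetra-O-benzyl-(−)-epiafzelechin
Product: 19 (2R,3R,4S)-3,5,7-tris(benzyloxy)-2-[4-(benzyloxy)phenyl]-4-(2-ethoxyethoxy)chromane (4β ether), via flavan-4-yl cation 18 (not isolated)
Conditions: DDQ, 2-ethoxyethanol, CH2Cl2, rt
Reagents that add atoms: 2-ethoxyethanol, CCOCCO
Why: DDQ-mediated oxidative benzylic etherification, in which hydride is abstracted from the C4–H2 activated by the ring oxygens and the alcohol captures cation 18 on the face anti to the axial 3-OBn to give the 4β ether.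

Step 11
Reactants: 19 4β-(2-ethoxyethoxy) ether
Product: 20 8-bromo-3,5,7,4'-tetra-O-benzyl-4β-(2-ethoxyethoxy)-(−)-epiafzelechin
Conditions: NBS (1.0 equiv), CH2Cl2, −78 → 0 °C
Reagents that add atoms: N-bromosuccinimide, O=C1CCC(=O)N1Br
Why: Electrophilic aromatic bromination, for which C8 is the most nucleophilic position of the benzo ring in benzylated flavan-3-ols, so one equivalent of NBS at low temperature should stop at the 8-monobromide.

Step 12
Reactants: 20 8-bromo 4β-ether; 17 3,5,7,4'-tetra-O-benzyl-(−)-epiafzelechin (1.5 equiv)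
Product: 22 8-bromo-3,5,7,4'-tetra-O-benzylepiafzelechin-(4β→8)-3,5,7,4'-tetra-O-benzylepiafzelechin, via 8-bromoflavan-4-yl cation 21 (not isolated)
Conditions: TMSOTf (0.1 equiv), CH2Cl2, −78 °C
Reagents that add atoms: none
Why: Lewis acid-mediated Friedel–Crafts coupling of a flavan-4-yl cation, in which C8 of 17 attacks cation 21 anti to the axial 3-OBn to set the 4β→8 bond between rings F and G, while the bromine at C8 of the electrophile blocks self-condensation.

Step 13
Reactants: 22 8-bromo dimer; 14 aldehyde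
Product: 24 dimer carrying at C8 of ring D the chain CH(OH)–CH(OBn)–CH(4-benzyloxyphenyl)–O–(3,5-dibenzyloxyphenyl) (both carbinol epimers), via 8-lithio dimer 23 (not isolated)
Conditions: n-BuLi, THF, −78 °C; then 14, −78 °C; then H2O; used crude
Reagents that add atoms: none
Why: Bromine–lithium exchange followed by 1,2-addition of the aryllithium to the aldehyde joins C8 of ring D to the future C4 of ring C, and the new carbinol centre need not be controlled because it is ionised in step 14.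

Step 14
Reactants: 24 carbinol
Product: 26 dodeca-O-benzyl epiafzelechin-(4β→8)-epiafzelechin-(4β→8)-epiafzelechin, via benzylic cation 25 (not isolated)
Conditions: TMSOTf (0.1 equiv), 4 Å MS, CH2Cl2 (2 mM), −78 → −40 °C; Et3N quench
Reagents that add atoms: none
Why: The acid ionises the C4–OH of 24 to cation 25, which is stabilised by the ether oxygens of ring D (at C7 and C8a ortho, at C5 para to C8), and an ortho carbon of the 3,5-dibenzyloxyphenyl ether attacks it to form the C4–C4a bond. The closest known reaction type is the acid-mediated intramolecular Friedel–Crafts alkylation (cyclodehydration) of 3-aryloxy-1-arylpropan-1-ols to 4-arylchromans. Ring C closes in a 6-exo-trig mode onto the exocyclic C4=C8 quinone-methide bond of the cation, with the attacking C4a=C8a arene bond endocyclic. The new C4 stereocentre is controlled by C3: allylic strain makes H3 eclipse the di-ortho-substituted ring D, so C4a, delivered from the C2 side, bonds anti to the C3–OBn bond (polar Felkin–Anh arrangement), and this should give the 3,4-trans (4β) isomer with the ring D aryl pseudo-axial and clear of the peri 5-OBn, which is also the isomer expected at equilibrium. Both carbinol epimers converge on the same cation. The step needs chemoselective ionisation at C4 over the C2–O1 aryl ether and the existing 4→8 bond, which the far greater stability of the trialkoxybenzyl cation and the low temperature should secure; regioselectivity is secured because only the two equivalent ortho carbons of ring A can reach C4 in a six-membered ring, and high dilution suppresses capture by free C6 positions.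

Step 15
Reactants: 26 dodeca-O-benzyl trimer
Product: 27 epiafzelechin-(4β→8)-epiafzelechin-(4β→8)-epiafzelechin (CNP0191553.1)
Conditions: H2 (1 atm), Pd(OH)2/C, THF/MeOH/H2O, rt
Reagents that add atoms: none
Why: Hydrogenolysis of the twelve benzyl ethers over Pd(OH)2/C, as used for benzylated proanthocyanidin oligomers, touches no stereocentre and is stopped before the ring C2–O1 bonds are cleaved.

**Compound list**

1 | (S)-4-benzyl-1,3-oxazolidin-2-one | O=C1N[C@@H](Cc2ccccc2)CO1 | starting material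
2 | (benzyloxy)acetyl chloride | ClC(=O)COCc1ccccc1 | starting material
3 | N-lithio-(S)-4-benzyl-1,3-oxazolidin-2-one (not isolated) | [Li]N1[C@@H](Cc2ccccc2)COC1=O | intermediate
4 | (S)-4-benzyl-3-[(benzyloxy)acetyl]-1,3-oxazolidin-2-one | O=C(COCc1ccccc1)N1[C@@H](Cc2ccccc2)COC1=O | intermediate
5 | 4-(benzyloxy)benzaldehyde | O=Cc1ccc(OCc2ccccc2)cc1 | starting material
6 | (Z)-dibutylboron enolate of 4 (not isolated) | CCCCB(CCCC)O/C(=C\OCc1ccccc1)N1[C@@H](Cc2ccccc2)COC1=O | intermediate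
7 | dibutylboron aldolate of 8 (not isolated) | CCCCB(CCCC)O[C@H](c1ccc(OCc2ccccc2)cc1)[C@@H](C(=O)N1[C@@H](Cc2ccccc2)COC1=O)OCc1ccccc1 | intermediate
8 | (S)-4-benzyl-3-[(2S,3R)-2-(benzyloxy)-3-[4-(benzyloxy)phenyl]-3-hydroxypropanoyl]-1,3-oxazolidin-2-one | O[C@H](c1ccc(OCc2ccccc2)cc1)[C@@H](C(=O)N1[C@@H](Cc2ccccc2)COC1=O)OCc1ccccc1 | intermediate
9 | (1R,2R)-2-(benzyloxy)-1-[4-(benzyloxy)phenyl]propane-1,3-diol | O[C@H](c1ccc(OCc2ccccc2)cc1)[C@@H](CO)OCc1ccccc1 | intermediate
10 | (1R,2R)-2-(benzyloxy)-1-[4-(benzyloxy)phenyl]-3-[(tert-butyldiphenylsilyl)oxy]propan-1-ol | O[C@H](c1ccc(OCc2ccccc2)cc1)[C@@H](CO[Si](c1ccccc1)(c1ccccc1)C(C)(C)C)OCc1ccccc1 | intermediate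
11 | 1,3-bis(benzyloxy)-5-bromobenzene | Brc1cc(OCc2ccccc2)cc(OCc2ccccc2)c1 | starting material
12 | tert-butyl{[(2R,3R)-2-(benzyloxy)-3-[4-(benzyloxy)phenyl]-3-[3,5-bis(benzyloxy)phenoxy]propyl]oxy}diphenylsilane | c1c(OCc2ccccc2)cc(OCc2ccccc2)cc1O[C@H](c1ccc(OCc2ccccc2)cc1)[C@@H](CO[Si](c1ccccc1)(c1ccccc1)C(C)(C)C)OCc1ccccc1 | intermediate
13 | (2R,3R)-2-(benzyloxy)-3-[4-(benzyloxy)phenyl]-3-[3,5-bis(benzyloxy)phenoxy]propan-1-ol | c1c(OCc2ccccc2)cc(OCc2ccccc2)cc1O[C@H](c1ccc(OCc2ccccc2)cc1)[C@@H](CO)OCc1ccccc1 | intermediate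
14 | (2S,3R)-2-(benzyloxy)-3-[4-(benzyloxy)phenyl]-3-[3,5-bis(benzyloxy)phenoxy]propanal | c1c(OCc2ccccc2)cc(OCc2ccccc2)cc1O[C@H](c1ccc(OCc2ccccc2)cc1)[C@@H](C=O)OCc1ccccc1 | intermediate
15 | (−)-epiafzelechin, (2R,3R)-2-(4-hydroxyphenyl)chromane-3,5,7-triol | Oc1ccc(cc1)[C@H]1Oc2cc(O)cc(O)c2C[C@H]1O | starting material
16 | 5,7,4'-tri-O-benzyl-(−)-epiafzelechin | c1ccccc1COc1ccc(cc1)[C@H]1Oc2cc(OCc3ccccc3)cc(OCc3ccccc3)c2C[C@H]1O | intermediate
17 | 3,5,7,4'-tetra-O-benzyl-(−)-epiafzelechin | c1ccccc1COc1ccc(cc1)[C@H]1Oc2cc(OCc3ccccc3)cc(OCc3ccccc3)c2C[C@H]1OCc1ccccc1 | intermediate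
18 | flavan-4-yl cation of 17 (not isolated) | c1ccccc1COc1ccc(cc1)[C@H]1Oc2cc(OCc3ccccc3)cc(OCc3ccccc3)c2[CH+][C@H]1OCc1ccccc1 | intermediate
19 | (2R,3R,4S)-3,5,7-tris(benzyloxy)-2-[4-(benzyloxy)phenyl]-4-(2-ethoxyethoxy)chromane (4β ether) | c1ccccc1COc1ccc(cc1)[C@H]1Oc2cc(OCc3ccccc3)cc(OCc3ccccc3)c2[C@H](OCCOCC)[C@H]1OCc1ccccc1 | intermediate
20 | 8-bromo-3,5,7,4'-tetra-O-benzyl-4β-(2-ethoxyethoxy)-(−)-epiafzelechin | c1ccccc1COc1ccc(cc1)[C@H]1Oc2c(Br)c(OCc3ccccc3)cc(OCc3ccccc3)c2[C@H](OCCOCC)[C@H]1OCc1ccccc1 | intermediate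
21 | 8-bromoflavan-4-yl cation of 20 (not isolated) | c1ccccc1COc1ccc(cc1)[C@H]1Oc2c(Br)c(OCc3ccccc3)cc(OCc3ccccc3)c2[CH+][C@H]1OCc1ccccc1 | intermediate
22 | 8-bromo-3,5,7,4'-tetra-O-benzylepiafzelechin-(4β→8)-3,5,7,4'-tetra-O-benzylepiafzelechin | c5ccccc5COc1ccc([C@H]2Oc3c(c(OCc5ccccc5)cc(OCc5ccccc5)c3Br)[C@H](c3c(OCc5ccccc5)cc(OCc5ccccc5)c4c3O[C@H](c3ccc(OCc5ccccc5)cc3)[C@H](OCc5ccccc5)C4)[C@H]2OCc5ccccc5)cc1 | intermediate
23 | 8-lithio analogue of 22 (not isolated) | c5ccccc5COc1ccc([C@H]2Oc3c(c(OCc5ccccc5)cc(OCc5ccccc5)c3[Li])[C@H](c3c(OCc5ccccc5)cc(OCc5ccccc5)c4c3O[C@H](c3ccc(OCc5ccccc5)cc3)[C@H](OCc5ccccc5)C4)[C@H]2OCc5ccccc5)cc1 | intermediate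
24 | carbinol: octa-O-benzyl dimer with CH(OH)–CH(OBn)–CH(4-benzyloxyphenyl)–O–(3,5-dibenzyloxyphenyl) at C8 of ring D, chain configuration as in 14, both carbinol epimers | c5ccccc5COc1ccc([C@H]2Oc3c(c(OCc5ccccc5)cc(OCc5ccccc5)c3C(O)[C@@H](OCc5ccccc5)[C@@H](c4ccc(OCc5ccccc5)cc4)Oc4cc(OCc5ccccc5)cc(OCc5ccccc5)c4)[C@H](c3c(OCc5ccccc5)cc(OCc5ccccc5)c4c3O[C@H](c3ccc(OCc5ccccc5)cc3)[C@H](OCc5ccccc5)C4)[C@H]2OCc5ccccc5)cc1 | intermediate
25 | ring D-stabilised benzylic cation from 24 (not isolated) | c5ccccc5COc1ccc([C@H]2Oc3c(c(OCc5ccccc5)cc(OCc5ccccc5)c3[CH+][C@@H](OCc5ccccc5)[C@@H](c4ccc(OCc5ccccc5)cc4)Oc4cc(OCc5ccccc5)cc(OCc5ccccc5)c4)[C@H](c3c(OCc5ccccc5)cc(OCc5ccccc5)c4c3O[C@H](c3ccc(OCc5ccccc5)cc3)[C@H](OCc5ccccc5)C4)[C@H]2OCc5ccccc5)cc1 | intermediate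
26 | dodeca-O-benzyl epiafzelechin-(4β→8)-epiafzelechin-(4β→8)-epiafzelechin | c5ccccc5COc1ccc([C@H]2Oc3c(c(OCc5ccccc5)cc(OCc5ccccc5)c3[C@H]3c4c(OCc5ccccc5)cc(OCc5ccccc5)cc4O[C@H](c4ccc(OCc5ccccc5)cc4)[C@@H]3OCc5ccccc5)[C@H](c3c(OCc5ccccc5)cc(OCc5ccccc5)c4c3O[C@H](c3ccc(OCc5ccccc5)cc3)[C@H](OCc5ccccc5)C4)[C@H]2OCc5ccccc5)cc1 | intermediate
27 | epiafzelechin-(4β→8)-epiafzelechin-(4β→8)-epiafzelechin (CNP0191553.1) | Oc1ccc([C@H]2Oc3c(c(O)cc(O)c3[C@H]3c4c(O)cc(O)cc4O[C@H](c4ccc(O)cc4)[C@@H]3O)[C@H](c3c(O)cc(O)c4c3O[C@H](c3ccc(O)cc3)[C@H](O)C4)[C@H]2O)cc1 | target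

**Step count and risks**

Total steps: 15. Longest linear sequence: 10 steps (steps 1–7, then 13, 14, 15).

Steps most likely to fail:

Step 14. What may go wrong: insufficient facial discrimination at the cationic C4, ionisation of the C2–O1 aryl ether, or acid-induced scission of the existing 4→8 bond. The fallback reverts to the classical polarity; it sets out from 14 and 22 and comes back at 26. Bromide 22 is treated with n-BuLi in THF at −78 °C and quenched with MeOH to give the debrominated octa-O-benzyl dimer F2. Aldehyde 14 and F2 (2 equiv) are then combined with TMSOTf in CH2Cl2 at −78 °C. Ring C now closes first, by intramolecular Friedel–Crafts hydroxyalkylation of ring A onto the aldehyde, to the protected flavan-3,4-diol F1. Its 4-OH ionises in the same flask, and C8 of ring D of F2 attacks the flavan-4-yl cation anti to the axial 3-OBn, giving 26.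

Step 13. What may go wrong: proton transfer from the α-carbon of 14 to the hindered aryllithium, followed by β-elimination of the aryloxide, so that the aldehyde is consumed without C–C bond formation. The fallback sets out from 14 and comes back at 24. Pinnick oxidation (NaClO2, NaH2PO4, 2-methyl-2-butene, t-BuOH/H2O) gives the carboxylic acid F3. Coupling with MeNHOMe·HCl (EDC·HCl, i-Pr2NEt, CH2Cl2) gives the Weinreb amide F4, whose α-proton is far less acidic and whose tetrahedral chelate cannot eliminate before work-up. Addition of aryllithium 23 (from 22, n-BuLi, THF, −78 °C) gives the aryl ketone F5, and NaBH4 in THF/MeOH reduces it to 24.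

Step 5. What may go wrong: slow C–O coupling of the hindered secondary alkoxide, with competing reduction of the aryl bromide. The fallback sets out from 10 and comes back at 12. Dess–Martin oxidation of 10 gives the α-benzyloxy ketone F6. Chelation-controlled reduction with Zn(BH4)2 in Et2O at −20 °C should give the anti alcohol F7. Mitsunobu etherification with 3,5-bis(benzyloxy)phenol (PPh3, DIAD, toluene, 0 °C) then forms the aryl ether with inversion at the benzylic carbon, which is the configuration of 12.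

Further compounds
F1 | step 14 | (2R,3R)-3,5,7-tris(benzyloxy)-2-[4-(benzyloxy)phenyl]chroman-4-ol (protected flavan-3,4-diol, both C4 epimers) | c1ccccc1COc1ccc(cc1)[C@H]1Oc2cc(OCc3ccccc3)cc(OCc3ccccc3)c2C(O)[C@H]1OCc1ccccc1
F2 | step 14 | 3,5,7,4'-tetra-O-benzylepiafzelechin-(4β→8)-3,5,7,4'-tetra-O-benzylepiafzelechin (debrominated dimer) | c5ccccc5COc1ccc([C@H]2Oc3c(c(OCc5ccccc5)cc(OCc5ccccc5)c3)[C@H](c3c(OCc5ccccc5)cc(OCc5ccccc5)c4c3O[C@H](c3ccc(OCc5ccccc5)cc3)[C@H](OCc5ccccc5)C4)[C@H]2OCc5ccccc5)cc1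
F3 | step 13 | (2S,3R)-2-(benzyloxy)-3-[4-(benzyloxy)phenyl]-3-[3,5-bis(benzyloxy)phenoxy]propanoic acid | c1c(OCc2ccccc2)cc(OCc2ccccc2)cc1O[C@H](c1ccc(OCc2ccccc2)cc1)[C@@H](C(O)=O)OCc1ccccc1
F4 | step 13 | (2S,3R)-2-(benzyloxy)-3-[4-(benzyloxy)phenyl]-3-[3,5-bis(benzyloxy)phenoxy]-N-methoxy-N-methylpropanamide | c1c(OCc2ccccc2)cc(OCc2ccccc2)cc1O[C@H](c1ccc(OCc2ccccc2)cc1)[C@@H](C(=O)N(C)OC)OCc1ccccc1
F5 | step 13 | aryl ketone corresponding to 24 (C=O in place of CH(OH) at C8 of ring D) | c5ccccc5COc1ccc([C@H]2Oc3c(c(OCc5ccccc5)cc(OCc5ccccc5)c3C(=O)[C@@H](OCc5ccccc5)[C@@H](c4ccc(OCc5ccccc5)cc4)Oc4cc(OCc5ccccc5)cc(OCc5ccccc5)c4)[C@H](c3c(OCc5ccccc5)cc(OCc5ccccc5)c4c3O[C@H](c3ccc(OCc5ccccc5)cc3)[C@H](OCc5ccccc5)C4)[C@H]2OCc5ccccc5)cc1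
F6 | step 5 | (R)-2-(benzyloxy)-1-[4-(benzyloxy)phenyl]-3-[(tert-butyldiphenylsilyl)oxy]propan-1-one | O=C(c1ccc(OCc2ccccc2)cc1)[C@@H](CO[Si](c1ccccc1)(c1ccccc1)C(C)(C)C)OCc1ccccc1
F7 | step 5 | (1S,2R)-2-(benzyloxy)-1-[4-(benzyloxy)phenyl]-3-[(tert-butyldiphenylsilyl)oxy]propan-1-ol | O[C@@H](c1ccc(OCc2ccccc2)cc1)[C@@H](CO[Si](c1ccccc1)(c1ccccc1)C(C)(C)C)OCc1ccccc1
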